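## The problem

Lobophynin B (25) is a cembranoid in which a 14-membered carbocycle (C1–C14) shares its C1–C2 edge with a 2,5-dihydrofuran (O, C2, C1, C15, C16); C15 carries the acetoxymethyl carbon C17. The fusion alkene C1=C15 is tetrasubstituted, C3=C4 and C11=C12 are E trisubstituted alkenes, and C7–C8 is a trans trisubstituted epoxide. There are three stereocentres, C2 (R) and C7/C8 (R,R). They lie four atoms apart in a flexible ring, so neither element can be relied on to control the other and each has to be set by a reagent. The groups that will not stand rough treatment are the epoxide (acid, Lewis acid, hydride), the doubly allylic C2–O bond (ionisation, oxidation of the ring to a furan), the allylic acetate and the E alkenes. The chain C2–C13 with its three methyl branches is the skeleton of (2E,6E)-farnesol (1), so the carbon work is limited to adding C1 and C14–C17, oxidising C13 and joining C13 to C14. The feature that opens the route is that the ring oxygen bridges C2 and C16 across C1=C15 while C15 also bears the oxygenated carbon C17. The dihydrofuran is therefore the 1,3-oxygen-shift isomer of a C15–C16 oxirane carrying a C1=C2 vinyl group, and an oxirane with a CH2O arm on its substituted carbon is what asymmetric epoxidation of a 2-substituted allylic alcohol delivers.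

## Retrosynthesis

**C17 acetate (25 ⇒ 24 ⇒ 23).** The ester C–O bond is cut last and O17 is carried as the tert-butyldiphenylsilyl ether 23. An acetate beside the oxirane would invite neighbouring-group opening in the key step, and an allylic acetate is a liability towards low-valent nickel; the bulky silyl ether is inert to both. The forward steps are a fluoride desilylation and an acetylation, both harmless to epoxide and dihydrofuran.

**C13–C14 (23 ⇒ 22).** The macrocycle is opened at the one ring bond that is sp3–sp3 and allylic on both sides. This cut lets both termini be made in the same way, as the primary allylic bromides of 22, without ever telling the two ends apart. A cut at C14–C1 would need an sp2 coupling at the crowded fusion carbon, and a cut at C2–C3 would break the farnesyl chain. The forward reaction must couple head to head under high dilution, keep C11=C12 E and spare the epoxide.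

**Bromides and epoxide (22 ⇒ 20 ⇒ 19 ⇒ 18).** The bromides come from diol 20, the diol from bis-silyl ether 19, and the C7–C8 oxirane is removed to give triene 18. Epoxidation belongs on the open chain: in 18, C7=C8 is the only trisubstituted alkene without an allylic oxygen, whereas after ring closure C11=C12 would be just as electron-rich. It belongs after the key step so that no second oxirane meets the copper Lewis acid. The forward steps ask for catalyst-controlled, site-selective epoxidation and for removal of two TBS groups beside a TBDPS group and an epoxide.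

**O–C2 (18 ⇒ 17, key step).** Cutting O–C2 and reconnecting the oxygen to C15 turns the dihydrofuran into the dienyl oxirane 17. This removes the ring, moves the alkene from C1=C15 to C1=C2, and relocates the stereocentre from C2 to C15, where an epoxidation can set it. Cutting O–C16 instead (etherification of a diol) would leave C2 to be set as a carbinol flanked by two alkenes and would require a stereodefined tetrasubstituted alkene beforehand. The forward isomerisation must return the oxygen to C2, not C4, and must pass the configuration of C15 on to C2.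

**Oxirane (17 ⇒ 16 ⇒ 15).** The silyl group is removed to give epoxy alcohol 16, and the oxirane oxygen is removed to give the cross-conjugated triene alcohol 15. O17 is the only free hydroxyl, so a Sharpless epoxidation is directed to C15=C16 alone among five alkenes. The forward step must tolerate a product that is a tertiary, dienyl-substituted oxirane.

**C1–C15 (15 ⇒ 13 + 14).** The sp2–sp2 bond is cut to vinylstannane 13 and 2-bromoprop-2-en-1-ol (14), which brings C15, C16 and C17 with the hydroxyl already free. A Stille coupling keeps both alkene geometries.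

**C1–Sn (13 ⇒ 12 ⇒ 11 ⇒ 10).** The stannane is traced through alcohol 12 and ester 11 to ynoate 10. Carrying C14 at the ester level is deliberate: the ester polarises the alkyne so that tin goes to C1, whereas with a CH2O group at C14 the oxygen and the conjugated alkene would direct tin to opposite carbons. Syn addition then fixes C14 cis to C3, the geometry the key step needs. The price is one reduction.

**C1 and C14 (10 ⇒ 9 ⇒ 7 + 8; 7 ⇒ 6).** The C1–C14 bond is cut to lithium acetylide 9 and methyl chloroformate (8). The acetylide comes from dibromoalkene 7, and 7 from enal 6 by a one-carbon Corey–Fuchs homologation that supplies C1.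

**Chain (6 ⇒ 5 ⇒ 4 ⇒ 3 ⇒ 2 ⇒ 1).** Enal 6 is farnesol (1) oxidised at both ends. The acetate 2 allows selective allylic oxidation of the terminal E methyl group (3), and a protecting-group exchange (4, 5) and oxidation give 6. All three chain alkenes are bought with 1.

## Roads not taken

**Alternative 1:** [2,3]-Wittig ring contraction. The cut is C1–C2. The ring is first closed as the 17-membered ether A2, in which oxygen links the propargylic carbon C2 to C16 of an allylic ether. In the forward key step a single enantiomer of lithium bis(1-phenylethyl)amide removes a C2 proton, and the [2,3]-shift forms C1–C2 and contracts the ring to the 14-membered propargylic alcohol A1, with C15=C16 exocyclic.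
- Merits: the macrocycle is made by O-alkylation, the C–C bond forms inside the ring, no alkene geometry is at risk, and C2 is addressed directly.
- Weak points for 25: diastereoselection rests on a stoichiometric chiral base choosing between diastereotopic protons; the epoxide must survive a lithium amide; the new C1 stereocentre is later erased. A1 is also still far from 25: the C3≡C4 alkyne has to become the E methyl-bearing alkene beside an epoxide, and the exocyclic alkene has to be moved into the ring with O–C16 bond formation, which is an oxidative operation.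
- Comparison: its ring closure is more dependable than the nickel coupling of step 18. The chosen plan sets against this a redox-neutral dihydrofuran formation with every carbon in place, catalytic control of the stereocentre, and six steps from the key step to 25.

**Alternative 2:** carbonylative oxypalladation. The cuts are O–C16 and C15–C17; the precursor is the macrocyclic allenol A4 (C2 carbinol, exocyclic C1=C15=C16 allene). In the forward key step PdCl2(MeCN)2 (divalent palladium) with CO, MeOH and 1,4-benzoquinone adds the hydroxyl to C16, and the vinylpalladium at C15 is carbonylated to the methyl ester A3. Reduction and acetylation would finish 25.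
- Merits: ring and C17 arrive in one step on the finished macrocycle, C2 exists beforehand so no transfer of configuration is asked, and the end game is two steps.
- Weak points: the difficulty is moved into A4, a 14-membered ring with an exocyclic allene and a carbinol of defined configuration, with nothing to control C2 during ring closure. Electrophilic palladium chloride and an oxidant also meet an epoxide and three further alkenes.
- Comparison: for the security of C2 in the ring-forming step and for end-game length this road is the better one. The chosen plan answers with a key-step precursor reached in a linear sequence from 1 and with C2 derived from a catalytic asymmetric reaction on an open chain.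

**Alternative 3:** ring-closing alkyne metathesis. The cut is C3–C4, made as a triple bond. Diyne A6 carries two methyl-capped alkynes, and Mo(≡C-C6H4-4-OMe)(OSiPh3)3 (hexavalent molybdenum alkylidyne) closes the 14-membered cycloalkyne A5 with loss of the two caps. Hydroxyl-directed anti hydrometalation and methylation would then give E C3=C4, and etherification of O2 with C16 would close the dihydrofuran.
- Merits: this is among the most reliable macrocyclisations, it is indifferent to the epoxide and free of E/Z questions, and C2 can be set as a propargylic alcohol by well-tried asymmetric methods and is then simply retained.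
- Weak points: A6 needs a stereodefined tetrasubstituted alkene with three differently protected oxymethyl groups; the chain can no longer be taken whole from farnesol because C4 is an alkyne carbon; and the C4 methyl group is added after ring closure.
- Comparison: for ring closure and for C2 this road is stronger than the chosen one. The chosen plan sets step economy against it: the whole C2–C13 chain with three alkenes comes from 1, and the fusion alkene and ring ether form in one isomerisation. It accepts the weaker macrocyclisation, for which a fallback is given.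

Key step: step 14

Assumption: cembrane numbering is used throughout (ring C1–C14, branch C15–C17, oxygen between C2 and C16); the copper-mediated oxygen shift is taken to be suprafacial, which fixes D-(−)-diisopropyl tartrate for step 12.

## Route

Step 1
Reactants: 1 (2E,6E)-farnesol
Product: 2 (2E,6E)-farnesyl acetate
Conditions: Ac2O, pyridine, DMAP (cat.), CH2Cl2, 0 °C → rt
Reagents that add atoms: acetic anhydride, CC(=O)OC(C)=O
Why: Acylation of the primary allylic alcohol; the acetate protects O1 and deactivates the adjacent alkene towards the allylic oxidation that follows.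

Step 2
Reactants: 2 (2E,6E)-farnesyl acetate
Product: 3 (2E,6E,10E)-12-hydroxy-3,7,11-trimethyldodeca-2,6,10-trien-1-yl acetate
Conditions: SeO2 (cat.), t-BuOOH, salicylic acid (cat.), CH2Cl2, rt
Reagents that add atoms: tert-butyl hydroperoxide, CC(C)(C)OO (oxygen passed on through SeO2, O=[Se]=O)
Why: Selenium dioxide allylic oxidation (ene reaction, then [2,3]-shift) is selective for the E methyl group of the terminal trisubstituted alkene, the most electron-rich and least hindered site; this carbon becomes C13.

Step 3
Reactants: 3 (2E,6E,10E)-12-hydroxy-3,7,11-trimethyldodeca-2,6,10-trien-1-yl acetate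
Product: 4 (2E,6E,10E)-12-[(tert-butyldimethylsilyl)oxy]-3,7,11-trimethyldodeca-2,6,10-trien-1-yl acetate
Conditions: TBSCl, imidazole, DMF, rt
Reagents that add atoms: tert-butyldimethylsilyl chloride, CC(C)(C)[Si](C)(C)Cl
Why: Silylation of the new primary allylic alcohol; the TBS ether withstands the organolithium, hydride and palladium steps ahead.

Step 4
Reactants: 4 (2E,6E,10E)-12-[(tert-butyldimethylsilyl)oxy]-3,7,11-trimethyldodeca-2,6,10-trien-1-yl acetate
Product: 5 (2E,6E,10E)-12-[(tert-butyldimethylsilyl)oxy]-3,7,11-trimethyldodeca-2,6,10-trien-1-ol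
Conditions: K2CO3 (cat.), MeOH, rt
Reagents that add atoms: none
Why: Base-catalysed transesterification frees O1 without touching the silyl ether.

Step 5
Reactants: 5 (2E,6E,10E)-12-[(tert-butyldimethylsilyl)oxy]-3,7,11-trimethyldodeca-2,6,10-trien-1-ol
Product: 6 (2E,6E,10E)-12-[(tert-butyldimethylsilyl)oxy]-3,7,11-trimethyldodeca-2,6,10-trienal
Conditions: MnO2, CH2Cl2, rt
Reagents that add atoms: none
Why: MnO2 oxidises allylic alcohols to enals without E/Z isomerisation or over-oxidation; the aldehyde carbon is C2.

Step 6
Reactants: 6 (2E,6E,10E)-12-[(tert-butyldimethylsilyl)oxy]-3,7,11-trimethyldodeca-2,6,10-trienal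
Product: 7 tert-butyl{[(2E,6E,10E)-13,13-dibromo-2,6,10-trimethyltrideca-2,6,10,12-tetraen-1-yl]oxy}dimethylsilane
Conditions: CBr4, PPh3, Zn, CH2Cl2, 0 °C → rt
Reagents that add atoms: carbon tetrabromide, BrC(Br)(Br)Br
Why: First stage of the Corey–Fuchs reaction (Wittig olefination with Ph3P=CBr2), which works on β,β-disubstituted enals; the new carbon is C1, and zinc keeps the medium free of phosphorus bromides that could attack the silyl ether.

Step 7
Reactants: 7 tert-butyl{[(2E,6E,10E)-13,13-dibromo-2,6,10-trimethyltrideca-2,6,10,12-tetraen-1-yl]oxy}dimethylsilane; 8 methyl chloroformate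
Product: 10 methyl (4E,8E,12E)-14-[(tert-butyldimethylsilyl)oxy]-5,9,13-trimethyltetradeca-4,8,12-trien-2-ynoate, via lithium acetylide 9 (not isolated)
Conditions: n-BuLi (2.1 equiv), THF, −78 °C; then 8, −78 → 0 °C
Reagents that add atoms: none
Why: Second stage of the Corey–Fuchs reaction: bromine–lithium exchange, Fritsch–Buttenberg–Wiechell rearrangement and deprotonation give acetylide 9, which is acylated by 8 so that C14 enters at the ester level.

Step 8
Reactants: 10 methyl (4E,8E,12E)-14-[(tert-butyldimethylsilyl)oxy]-5,9,13-trimethyltetradeca-4,8,12-trien-2-ynoate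
Product: 11 methyl (2E,4E,8E,12E)-14-[(tert-butyldimethylsilyl)oxy]-5,9,13-trimethyl-2-(tributylstannyl)tetradeca-2,4,8,12-tetraenoate
Conditions: Bu3SnH, Pd(PPh3)4 (cat.), THF, 0 °C → rt
Reagents that add atoms: tributyltin hydride, CCCC[SnH](CCCC)CCCC
Why: Palladium-catalysed syn hydrostannation of a 2-ynoate places hydride on the β carbon (C2) and tin on the α carbon (C1), so the ester fixes the regiochemistry and syn addition puts C14 cis to C3.

Step 9
Reactants: 11 methyl (2E,4E,8E,12E)-14-[(tert-butyldimethylsilyl)oxy]-5,9,13-trimethyl-2-(tributylstannyl)tetradeca-2,4,8,12-tetraenoate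
Product: 12 (2E,4E,8E,12E)-14-[(tert-butyldimethylsilyl)oxy]-5,9,13-trimethyl-2-(tributylstannyl)tetradeca-2,4,8,12-tetraen-1-ol
Conditions: i-Bu2AlH, CH2Cl2, −78 °C; aq. potassium sodium tartrate
Reagents that add atoms: none
Why: 1,2-Reduction of the enoate to the allylic alcohol; vinylstannane, silyl ether and alkenes are inert to the aluminium hydride at −78 °C.

Step 10
Reactants: 12 (2E,4E,8E,12E)-14-[(tert-butyldimethylsilyl)oxy]-5,9,13-trimethyl-2-(tributylstannyl)tetradeca-2,4,8,12-tetraen-1-ol
Product: 13 tributyl[(2E,4E,8E,12E)-1,14-bis[(tert-butyldimethylsilyl)oxy]-5,9,13-trimethyltetradeca-2,4,8,12-tetraen-2-yl]stannane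
Conditions: TBSCl, imidazole, DMF, rt
Reagents that add atoms: tert-butyldimethylsilyl chloride, CC(C)(C)[Si](C)(C)Cl
Why: Silylation; O14 must be masked so that only O17 can direct the epoxidation of step 12, and it then shares the fate of O13 up to the ring closure.

Step 11
Reactants: 13 tributyl[(2E,4E,8E,12E)-1,14-bis[(tert-butyldimethylsilyl)oxy]-5,9,13-trimethyltetradeca-2,4,8,12-tetraen-2-yl]stannane; 14 2-bromoprop-2-en-1-ol
Product: 15 (3Z,5E,9E,13E)-15-[(tert-butyldimethylsilyl)oxy]-3-{[(tert-butyldimethylsilyl)oxy]methyl}-6,10,14-trimethyl-2-methylidenepentadeca-3,5,9,13-tetraen-1-ol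
Conditions: Pd(PPh3)4 (cat.), CuI (cat.), CsF, DMF, 45 °C
Reagents that add atoms: none
Why: Stille coupling with copper and fluoride co-promotion, the usual remedy for α-branched vinylstannanes; both alkene geometries are retained (the 3Z descriptor only reflects the priority of CH2O over the new vinyl carbon) and the free hydroxyl of 14 is tolerated.

Step 12
Reactants: 15 (3Z,5E,9E,13E)-15-[(tert-butyldimethylsilyl)oxy]-3-{[(tert-butyldimethylsilyl)oxy]methyl}-6,10,14-trimethyl-2-methylidenepentadeca-3,5,9,13-tetraen-1-ol
Product: 16 {(2R)-2-[(2E,4E,8E,12E)-1,14-bis[(tert-butyldimethylsilyl)oxy]-5,9,13-trimethyltetradeca-2,4,8,12-tetraen-2-yl]oxiran-2-yl}methanol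
Conditions: Ti(OiPr)4 (cat.), D-(−)-diisopropyl tartrate (cat.), t-BuOOH, 4 Å molecular sieves, CH2Cl2, −25 °C; non-acidic work-up
Reagents that add atoms: tert-butyl hydroperoxide, CC(C)(C)OO
Why: Sharpless asymmetric epoxidation: titanium binds O17 and delivers oxygen only to the allylic C15=C16 alkene; with D-(−)-tartrate a 2-substituted prop-2-en-1-ol should give the (R)-oxirane carbon (the enantiomer of what L-(+)-tartrate gives in this substrate class), and catalytic titanium, sieves and low temperature limit opening of the sensitive product.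

Step 13
Reactants: 16 {(2R)-2-[(2E,4E,8E,12E)-1,14-bis[(tert-butyldimethylsilyl)oxy]-5,9,13-trimethyltetradeca-2,4,8,12-tetraen-2-yl]oxiran-2-yl}methanol
Product: 17 tert-butyl({(2S)-2-[(2E,4E,8E,12E)-1,14-bis[(tert-butyldimethylsilyl)oxy]-5,9,13-trimethyltetradeca-2,4,8,12-tetraen-2-yl]oxiran-2-yl}methoxy)diphenylsilane
Conditions: TBDPSCl, imidazole, CH2Cl2, 0 °C → rt
Reagents that add atoms: tert-butyldiphenylsilyl chloride, CC(C)(C)[Si](Cl)(c1ccccc1)c1ccccc1
Why: Silylation of the primary alcohol removes the free hydroxyl (Payne-type migration, chelation) before the Lewis-acid step and marks O17 for late release; the descriptor changes from R to S only because C17 now outranks C16, the centre itself is untouched.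

Step 14
Reactants: 17 tert-butyl({(2S)-2-[(2E,4E,8E,12E)-1,14-bis[(tert-butyldimethylsilyl)oxy]-5,9,13-trimethyltetradeca-2,4,8,12-tetraen-2-yl]oxiran-2-yl}methoxy)diphenylsilane
Product: 18 tert-butyl({(5R)-4-{[(tert-butyldimethylsilyl)oxy]methyl}-5-[(1E,5E,9E)-11-[(tert-butyldimethylsilyl)oxy]-2,6,10-trimethylundeca-1,5,9-trien-1-yl]-2,5-dihydrofuran-3-yl}methoxy)diphenylsilane
Conditions: Cu(CF3COCHCOCF3)2 (5 mol%), toluene, 80–110 °C
Reagents that add atoms: none
Why: The copper centre activates the oxirane (as the divalent Lewis acid at oxygen or, after reduction in situ, as monovalent copper adding to the alkene terminus) so that the tertiary allylic C15–O bond breaks while the oxygen, still tethered through C16, bonds to C2; ring strain drives this formal 1,3-oxygen shift. The closest known reaction type is the copper-catalysed ring expansion of vinyl oxiranes to 2,5-dihydrofurans, which is reported to be stereospecific for E alkenes; the new element here is only the substrate, a dienyl oxirane whose stereocentre is the quaternary carbon that becomes sp2. The dihydrofuran closes by 5-endo attack of the C16 alkoxide on the C2 terminus of the C15–C1–C2 allyl unit, possible only from the rotamer with C16 s-cis to C2, which is unstrained because the E alkene puts H and not C3 beside C16. C2 is controlled by the C15 centre from step 12 together with the E geometry of C1=C2: a suprafacial shift converts (15S)-17 into (2R)-18. Should the copper pathway run antarafacially instead (anti addition of copper at C2, then C–O reductive elimination), it would be equally stereospecific and the same product would come from the enantiomeric oxirane, made with L-(+)-tartrate in step 12. The step needs C2 over C4 selectivity, secured because closure at C4 (seven-membered ring) requires the s-cis C1=C2–C3=C4 rotamer that the two C4 substituents disfavour, and it needs a short-lived ion pair, favoured by toluene, a low catalyst loading and the lowest temperature that still turns over. No other oxirane is present, so the Lewis acid has a single site of attack.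

Step 15
Reactants: 18 tert-butyl({(5R)-4-{[(tert-butyldimethylsilyl)oxy]methyl}-5-[(1E,5E,9E)-11-[(tert-butyldimethylsilyl)oxy]-2,6,10-trimethylundeca-1,5,9-trien-1-yl]-2,5-dihydrofuran-3-yl}methoxy)diphenylsilane
Product: 19 (2R,7R,8R)-7,8-epoxide of 18 (oxirane across C7–C8, all else unchanged)
Conditions: 1,2:4,5-di-O-isopropylidene-β-D-erythro-2,3-hexodiulo-2,6-pyranose (0.3 equiv), KHSO5 (as 2KHSO5·KHSO4·K2SO4), K2CO3, Bu4NHSO4, MeCN–CH2(OMe)2–aq. Na2B4O7 buffer, 0 °C, limited oxidant
Reagents that add atoms: potassium peroxymonosulfate, [K+].OOS(=O)(=O)[O-]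
Why: Shi epoxidation (chiral dioxirane, spiro transition state): the D-fructose-derived ketone gives (R,R)-epoxides from E trisubstituted alkenes, so C7 and C8 are set by the catalyst; C7=C8 is the only alkene without an electron-withdrawing allylic oxygen, and limiting the oxidant secures mono-epoxidation.

Step 16
Reactants: 19 (2R,7R,8R)-7,8-epoxide of 18
Product: 20 (2R,7R,8R)-7,8-epoxy-13,14-diol (19 with both tert-butyldimethylsilyl groups removed, O17 still tert-butyldiphenylsilylated)
Conditions: HF·pyridine, pyridine, THF, 0 °C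
Reagents that add atoms: none
Why: Buffered HF·pyridine cleaves primary TBS ethers much faster than a primary TBDPS ether and, with excess pyridine, leaves trisubstituted epoxides intact.

Step 17
Reactants: 20 (2R,7R,8R)-7,8-epoxy-13,14-diol
Product: 22 (2R,7R,8R)-13,14-dibromo-7,8-epoxide (20 with both hydroxyls replaced by bromine), via bismesylate 21 (not isolated)
Conditions: MsCl, Et3N, THF, −40 °C; then LiBr, −40 → 0 °C
Reagents that add atoms: lithium bromide, [Li+].[Br-]
Why: Mesylation followed by SN2 displacement with bromide is the standard non-acidic way to make allylic bromides beside a trisubstituted epoxide; 22 is used at once.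

Step 18
Reactants: 22 (2R,7R,8R)-13,14-dibromo-7,8-epoxide
Product: 23 (2R,7R,8R)-17-[(tert-butyldiphenylsilyl)oxy]-2,16:7,8-diepoxycembra-1(15),3E,11E-triene
Conditions: Ni(CO)4 (excess), N-methylpyrrolidone, 50 °C, slow addition to about 2 mM
Reagents that add atoms: none
Why: Nickel-mediated reductive allyl–allyl coupling of an α,ω-bis(allylic bromide) through allylnickel bromide intermediates joins the two primary termini head to head and is the classical closure of 14-membered 1,5-diene rings of the cembrane type; slow addition favours ring closure over oligomerisation.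

Step 19
Reactants: 23 (2R,7R,8R)-17-[(tert-butyldiphenylsilyl)oxy]-2,16:7,8-diepoxycembra-1(15),3E,11E-triene
Product: 24 (2R,7R,8R)-2,16:7,8-diepoxycembra-1(15),3E,11E-trien-17-ol
Conditions: Bu4NF, THF, 0 °C → rt
Reagents that add atoms: none
Why: Fluoride cleavage of the silyl ether; epoxide, dihydrofuran and alkenes are inert to Bu4NF.

Step 20
Reactants: 24 (2R,7R,8R)-2,16:7,8-diepoxycembra-1(15),3E,11E-trien-17-ol
Product: 25 lobophynin B, (2R,7R,8R)-2,16:7,8-diepoxycembra-1(15),3E,11E-trien-17-yl acetate
Conditions: Ac2O, pyridine, DMAP (cat.), CH2Cl2, 0 °C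
Reagents that add atoms: acetic anhydride, CC(=O)OC(C)=O
Why: Acetylation of the primary allylic alcohol under basic conditions completes the target without touching the epoxide or the C2–O bond.

## Compound list

1 | (2E,6E)-farnesol, (2E,6E)-3,7,11-trimethyldodeca-2,6,10-trien-1-ol | OC/C=C(\C)CC/C=C(\C)CCC=C(C)C | starting material
2 | (2E,6E)-farnesyl acetate | CC(=O)OC/C=C(\C)CC/C=C(\C)CCC=C(C)C | intermediate
3 | (2E,6E,10E)-12-hydroxy-3,7,11-trimethyldodeca-2,6,10-trien-1-yl acetate | CC(=O)OC/C=C(\C)CC/C=C(\C)CC/C=C(\C)CO | intermediate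
4 | (2E,6E,10E)-12-[(tert-butyldimethylsilyl)oxy]-3,7,11-trimethyldodeca-2,6,10-trien-1-yl acetate | CC(=O)OC/C=C(\C)CC/C=C(\C)CC/C=C(\C)CO[Si](C)(C)C(C)(C)C | intermediate
5 | (2E,6E,10E)-12-[(tert-butyldimethylsilyl)oxy]-3,7,11-trimethyldodeca-2,6,10-trien-1-ol | OC/C=C(\C)CC/C=C(\C)CC/C=C(\C)CO[Si](C)(C)C(C)(C)C | intermediate
6 | (2E,6E,10E)-12-[(tert-butyldimethylsilyl)oxy]-3,7,11-trimethyldodeca-2,6,10-trienal | O=C/C=C(\C)CC/C=C(\C)CC/C=C(\C)CO[Si](C)(C)C(C)(C)C | intermediate
7 | tert-butyl{[(2E,6E,10E)-13,13-dibromo-2,6,10-trimethyltrideca-2,6,10,12-tetraen-1-yl]oxy}dimethylsilane | BrC(Br)=C/C=C(\C)CC/C=C(\C)CC/C=C(\C)CO[Si](C)(C)C(C)(C)C | intermediate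
8 | methyl chloroformate | COC(=O)Cl | starting material
9 | lithium acetylide of (3E,7E,11E)-13-[(tert-butyldimethylsilyl)oxy]-4,8,12-trimethyltrideca-3,7,11-trien-1-yne | [Li]C#C/C=C(\C)CC/C=C(\C)CC/C=C(\C)CO[Si](C)(C)C(C)(C)C | intermediate
10 | methyl (4E,8E,12E)-14-[(tert-butyldimethylsilyl)oxy]-5,9,13-trimethyltetradeca-4,8,12-trien-2-ynoate | COC(=O)C#C/C=C(\C)CC/C=C(\C)CC/C=C(\C)CO[Si](C)(C)C(C)(C)C | intermediate
11 | methyl (2E,4E,8E,12E)-14-[(tert-butyldimethylsilyl)oxy]-5,9,13-trimethyl-2-(tributylstannyl)tetradeca-2,4,8,12-tetraenoate | CCCC[Sn](CCCC)(CCCC)/C(C(=O)OC)=C/C=C(\C)CC/C=C(\C)CC/C=C(\C)CO[Si](C)(C)C(C)(C)C | intermediate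
12 | (2E,4E,8E,12E)-14-[(tert-butyldimethylsilyl)oxy]-5,9,13-trimethyl-2-(tributylstannyl)tetradeca-2,4,8,12-tetraen-1-ol | CCCC[Sn](CCCC)(CCCC)/C(CO)=C/C=C(\C)CC/C=C(\C)CC/C=C(\C)CO[Si](C)(C)C(C)(C)C | intermediate
13 | tributyl[(2E,4E,8E,12E)-1,14-bis[(tert-butyldimethylsilyl)oxy]-5,9,13-trimethyltetradeca-2,4,8,12-tetraen-2-yl]stannane | CCCC[Sn](CCCC)(CCCC)/C(CO[Si](C)(C)C(C)(C)C)=C/C=C(\C)CC/C=C(\C)CC/C=C(\C)CO[Si](C)(C)C(C)(C)C | intermediate
14 | 2-bromoprop-2-en-1-ol | OCC(Br)=C | starting material
15 | (3Z,5E,9E,13E)-15-[(tert-butyldimethylsilyl)oxy]-3-{[(tert-butyldimethylsilyl)oxy]methyl}-6,10,14-trimethyl-2-methylidenepentadeca-3,5,9,13-tetraen-1-ol | OCC(=C)/C(CO[Si](C)(C)C(C)(C)C)=C/C=C(\C)CC/C=C(\C)CC/C=C(\C)CO[Si](C)(C)C(C)(C)C | intermediate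
16 | {(2R)-2-[(2E,4E,8E,12E)-1,14-bis[(tert-butyldimethylsilyl)oxy]-5,9,13-trimethyltetradeca-2,4,8,12-tetraen-2-yl]oxiran-2-yl}methanol | OC[C@@]1(CO1)/C(CO[Si](C)(C)C(C)(C)C)=C/C=C(\C)CC/C=C(\C)CC/C=C(\C)CO[Si](C)(C)C(C)(C)C | intermediate
17 | tert-butyl({(2S)-2-[(2E,4E,8E,12E)-1,14-bis[(tert-butyldimethylsilyl)oxy]-5,9,13-trimethyltetradeca-2,4,8,12-tetraen-2-yl]oxiran-2-yl}methoxy)diphenylsilane | CC(C)(C)[Si](c1ccccc1)(c1ccccc1)OC[C@@]2(CO2)/C(CO[Si](C)(C)C(C)(C)C)=C/C=C(\C)CC/C=C(\C)CC/C=C(\C)CO[Si](C)(C)C(C)(C)C | intermediate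
18 | tert-butyl({(5R)-4-{[(tert-butyldimethylsilyl)oxy]methyl}-5-[(1E,5E,9E)-11-[(tert-butyldimethylsilyl)oxy]-2,6,10-trimethylundeca-1,5,9-trien-1-yl]-2,5-dihydrofuran-3-yl}methoxy)diphenylsilane | CC(C)(C)[Si](c1ccccc1)(c1ccccc1)OCC2=C(CO[Si](C)(C)C(C)(C)C)[C@@H](/C=C(\C)CC/C=C(\C)CC/C=C(\C)CO[Si](C)(C)C(C)(C)C)OC2 | intermediate
19 | (2R,7R,8R)-7,8-epoxide of 18 (13,14-bis-TBS ether, 17-TBDPS ether) | CC(C)(C)[Si](c1ccccc1)(c1ccccc1)OCC2=C(CO[Si](C)(C)C(C)(C)C)[C@@H](/C=C(\C)CC[C@H]3O[C@]3(C)CC/C=C(\C)CO[Si](C)(C)C(C)(C)C)OC2 | intermediate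
20 | (2R,7R,8R)-7,8-epoxy-13,14-diol, 17-TBDPS ether (open chain, dihydrofuran in place) | CC(C)(C)[Si](c1ccccc1)(c1ccccc1)OCC2=C(CO)[C@@H](/C=C(\C)CC[C@H]3O[C@]3(C)CC/C=C(\C)CO)OC2 | intermediate
21 | 13,14-bis(methanesulfonate) of 20 | CC(C)(C)[Si](c1ccccc1)(c1ccccc1)OCC2=C(COS(C)(=O)=O)[C@@H](/C=C(\C)CC[C@H]3O[C@]3(C)CC/C=C(\C)COS(C)(=O)=O)OC2 | intermediate
22 | (2R,7R,8R)-13,14-dibromo-7,8-epoxide, 17-TBDPS ether (20 with Br in place of both OH) | CC(C)(C)[Si](c1ccccc1)(c1ccccc1)OCC2=C(CBr)[C@@H](/C=C(\C)CC[C@H]3O[C@]3(C)CC/C=C(\C)CBr)OC2 | intermediate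
23 | (2R,7R,8R)-17-[(tert-butyldiphenylsilyl)oxy]-2,16:7,8-diepoxycembra-1(15),3E,11E-triene | CC(C)(C)[Si](c4ccccc4)(c5ccccc5)OCC1=C2CC/C(C)=C/CC[C@@]3(C)O[C@@H]3CC/C(C)=C/[C@H]2OC1 | intermediate
24 | (2R,7R,8R)-2,16:7,8-diepoxycembra-1(15),3E,11E-trien-17-ol | OCC1=C2CC/C(C)=C/CC[C@@]3(C)O[C@@H]3CC/C(C)=C/[C@H]2OC1 | intermediate
25 | lobophynin B, (2R,7R,8R)-2,16:7,8-diepoxycembra-1(15),3E,11E-trien-17-yl acetate | CC(=O)OCC1=C2CC/C(C)=C/CC[C@@]3(C)O[C@@H]3CC/C(C)=C/[C@H]2OC1 | target

## Step count and least certain steps

Total: 20 steps. Longest linear sequence: 20 steps (1 → 25); compounds 8 and 14 are bought.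

**Step 14 (key step).** The most likely failure is loss of stereochemical memory: ionisation of the C15–O bond gives a dienyl-stabilised cation that may live long enough for the C15–C1 bond to rotate before the alkoxide returns, eroding the configuration at C2. Lesser risks are hydride shift from C16 to C15 (Meinwald-type rearrangement to an aldehyde) and closure at C4. If the shift proves stereospecific but antarafacial, the remedy is already built in: L-(+)-tartrate in step 12.

The fallback removes the need for any transfer. It sets out from 12 and returns at 18.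
- 14 is silylated (TBDPSCl, imidazole) to tert-butyl[(2-bromoprop-2-en-1-yl)oxy]diphenylsilane F1.
- F1 is coupled with 12 under the conditions of step 11 to give (2Z,4E,8E,12E)-14-[(tert-butyldimethylsilyl)oxy]-2-{3-[(tert-butyldiphenylsilyl)oxy]prop-1-en-2-yl}-5,9,13-trimethyltetradeca-2,4,8,12-tetraen-1-ol F2, in which O14 is free and O17 protected.
- Sharpless epoxidation with L-(+)-diisopropyl tartrate, now directed by O14, epoxidises C1=C2 and sets C2 directly. It gives {(2S,3R)-2-{3-[(tert-butyldiphenylsilyl)oxy]prop-1-en-2-yl}-3-[(1E,5E,9E)-11-[(tert-butyldimethylsilyl)oxy]-2,6,10-trimethylundeca-1,5,9-trien-1-yl]oxiran-2-yl}methanol F3.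
- Silylation (TBSCl, imidazole) gives the tert-butyldimethylsilyl ether of that epoxy alcohol F4.
- Copper-catalysed ring expansion of F4 breaks the tertiary allylic C1–O bond and forms O–C16 at an unsubstituted CH2 terminus. No stereocentre is created in the ring-forming step, C2 keeps the configuration given by the epoxidation, and the product is 18.

**Step 18.** The likely failures are E/Z scrambling at C11=C12 through syn–anti isomerisation of the allylnickel intermediates, head-to-tail coupling or oligomerisation, and loss of an alkoxide from the allylnickel unit spanning C14–C1–C15, which carries CH2O groups on its terminus.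

The fallback replaces the reductive coupling by carbanion alkylation. It sets out from 22 and returns at 23.
- One equivalent of PhSO2Na in DMF at 0 °C substitutes the less hindered C13 bromide to give the C13 phenyl sulfone C14 bromide F5.
- KN(SiMe3)2 in THF at −78 °C under high dilution closes the ring by intramolecular SN2 alkylation of the sulfonyl carbanion at C14, giving the 13-(phenylsulfonyl) derivative of 23 F6. The C11=C12 geometry is not touched and no metal sits on the C14–C1–C15 unit.
- Reductive desulfonylation (Na(Hg), Na2HPO4, MeOH–THF, −20 °C) gives 23.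

**Step 15.** The likely failure is insufficient site selectivity: C3=C4 and C11=C12 are deactivated only by an allylic ether or silyl ether oxygen, so some epoxidation there, or double epoxidation, may accompany the wanted reaction.

The fallback strengthens the electronic bias. It sets out from 18 and returns at 20.
- HF·pyridine/pyridine removes both TBS groups to give the 13,14-diol of 18 F7.
- Ac2O/pyridine gives the 13,14-diacetate F8, in which both flanking alkenes carry allylic esters.
- Shi epoxidation as in step 15 gives the (7R,8R)-epoxy diacetate F9.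
- K2CO3 in MeOH gives 20.

**Step 12.** The likely failures are opening of the product by titanium or alkoxide, because the new oxirane is tertiary and dienyl-substituted, and an enantiomeric excess below that of simpler 2-substituted allylic alcohols.

The fallback uses nucleophilic epoxidation under iminium catalysis, with no Lewis acid. It sets out from 15 and returns at 16.
- MnO2 oxidises 15 to (3Z,5E,9E,13E)-15-[(tert-butyldimethylsilyl)oxy]-3-{[(tert-butyldimethylsilyl)oxy]methyl}-6,10,14-trimethyl-2-methylidenepentadeca-3,5,9,13-tetraenal F10.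
- Epoxidation of this α-substituted acrolein with aqueous H2O2 and α,α-diphenylprolinol trimethylsilyl ether (the enantiomer that gives the S product) gives (2S)-2-[(2E,4E,8E,12E)-1,14-bis[(tert-butyldimethylsilyl)oxy]-5,9,13-trimethyltetradeca-2,4,8,12-tetraen-2-yl]oxirane-2-carbaldehyde F11.
- NaBH4 in MeOH at 0 °C reduces F11 to 16.

## Further compounds

F1 | step 14 | tert-butyl[(2-bromoprop-2-en-1-yl)oxy]diphenylsilane | C=C(Br)CO[Si](c1ccccc1)(c1ccccc1)C(C)(C)C
F2 | step 14 | (2Z,4E,8E,12E)-14-[(tert-butyldimethylsilyl)oxy]-2-{3-[(tert-butyldiphenylsilyl)oxy]prop-1-en-2-yl}-5,9,13-trimethyltetradeca-2,4,8,12-tetraen-1-ol | C=C(CO[Si](c1ccccc1)(c1ccccc1)C(C)(C)C)/C(CO)=C/C=C(\C)CC/C=C(\C)CC/C=C(\C)CO[Si](C)(C)C(C)(C)C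
F3 | step 14 | {(2S,3R)-2-{3-[(tert-butyldiphenylsilyl)oxy]prop-1-en-2-yl}-3-[(1E,5E,9E)-11-[(tert-butyldimethylsilyl)oxy]-2,6,10-trimethylundeca-1,5,9-trien-1-yl]oxiran-2-yl}methanol | C=C(CO[Si](c1ccccc1)(c1ccccc1)C(C)(C)C)[C@@]1(CO)O[C@@H]1/C=C(\C)CC/C=C(\C)CC/C=C(\C)CO[Si](C)(C)C(C)(C)C
F4 | step 14 | tert-butyldimethylsilyl ether of F3 | C=C(CO[Si](c1ccccc1)(c1ccccc1)C(C)(C)C)[C@@]1(CO[Si](C)(C)C(C)(C)C)O[C@@H]1/C=C(\C)CC/C=C(\C)CC/C=C(\C)CO[Si](C)(C)C(C)(C)C
F5 | step 18 | C13 phenyl sulfone C14 bromide (22 with PhSO2 in place of the C13 bromine) | CC(C)(C)[Si](c1ccccc1)(c1ccccc1)OCC2=C(CBr)[C@@H](/C=C(\C)CC[C@H]3O[C@]3(C)CC/C=C(\C)CS(=O)(=O)c4ccccc4)OC2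
F6 | step 18 | 13-(phenylsulfonyl) derivative of 23 (C13 epimers) | CC(C)(C)[Si](c4ccccc4)(c5ccccc5)OCC1=C2CC(S(=O)(=O)c6ccccc6)/C(C)=C/CC[C@@]3(C)O[C@@H]3CC/C(C)=C/[C@H]2OC1
F7 | step 15 | 13,14-diol of 18 (both TBS groups removed, no epoxide) | CC(C)(C)[Si](c1ccccc1)(c1ccccc1)OCC2=C(CO)[C@@H](/C=C(\C)CC/C=C(\C)CC/C=C(\C)CO)OC2
F8 | step 15 | 13,14-diacetate of F7 | CC(C)(C)[Si](c1ccccc1)(c1ccccc1)OCC2=C(COC(C)=O)[C@@H](/C=C(\C)CC/C=C(\C)CC/C=C(\C)COC(C)=O)OC2
F9 | step 15 | (7R,8R)-epoxide of F8 | CC(C)(C)[Si](c1ccccc1)(c1ccccc1)OCC2=C(COC(C)=O)[C@@H](/C=C(\C)CC[C@H]3O[C@]3(C)CC/C=C(\C)COC(C)=O)OC2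
F10 | step 12 | (3Z,5E,9E,13E)-15-[(tert-butyldimethylsilyl)oxy]-3-{[(tert-butyldimethylsilyl)oxy]methyl}-6,10,14-trimethyl-2-methylidenepentadeca-3,5,9,13-tetraenal | O=CC(=C)/C(CO[Si](C)(C)C(C)(C)C)=C/C=C(\C)CC/C=C(\C)CC/C=C(\C)CO[Si](C)(C)C(C)(C)C
F11 | step 12 | (2S)-2-[(2E,4E,8E,12E)-1,14-bis[(tert-butyldimethylsilyl)oxy]-5,9,13-trimethyltetradeca-2,4,8,12-tetraen-2-yl]oxirane-2-carbaldehyde | O=C[C@@]1(CO1)/C(CO[Si](C)(C)C(C)(C)C)=C/C=C(\C)CC/C=C(\C)CC/C=C(\C)CO[Si](C)(C)C(C)(C)C
A1 | alternative 1 | 14-membered propargylic alcohol (C2 carbinol, C3≡C4, C1 bearing the 3-silyloxyprop-1-en-2-yl group, 7R,8R-epoxide) | O[C@@H]1C#CCC[C@H]2O[C@]2(C)CC/C=C(\C)CC[C@H]1C(=C)CO[Si](C)(C)C(C)(C)C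
A2 | alternative 1 | 17-membered propargyl allyl ether (oxygen between C2 and C16, 7R,8R-epoxide) | C1C#CCC[C@H]2O[C@]2(C)CC/C=C(\C)CC/C=C(\CO[Si](C)(C)C(C)(C)C)CO1
A3 | alternative 2 | methyl ester at C17 of the lobophynin B skeleton | COC(=O)C1=C2CC/C(C)=C/CC[C@@]3(C)O[C@@H]3CC/C(C)=C/[C@H]2OC1
A4 | alternative 2 | macrocyclic allenol (C2 carbinol, exocyclic C1=C15=C16 allene, 7R,8R-epoxide) | O[C@@H]1/C=C(\C)CC[C@H]2O[C@]2(C)CC/C=C(\C)CCC1=C=C
A5 | alternative 3 | 14-membered cycloalkyne (C3≡C4, O2 triethylsilyl, O16 4-methoxybenzyl, O17 TBS) | CC[Si](CC)(CC)O[C@@H]1C#CCC[C@H]2O[C@]2(C)CC/C=C(\C)CC/C1=C(/COCc3ccc(OC)cc3)CO[Si](C)(C)C(C)(C)C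
A6 | alternative 3 | open-chain diyne with two methyl-capped alkynes (precursor of A5) | CC#C[C@@H](O[Si](CC)(CC)CC)/C(CC/C(C)=C/CC[C@@]1(C)O[C@@H]1CCC#CC)=C(\COCc1ccc(OC)cc1)CO[Si](C)(C)C(C)(C)C
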